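(The constants were set for the occasion, and the outcome is calculated.)

In a one-step world, substrate meets carrier that stays fresh at the 4.0 mM charged and gives product, the substrate's half-life is 7.62 h, and no catalyst dies. The real flask is harder.

substrate 0.40 M; salt in the second phase 1.20 M; spent carrier 4.0 mM; volume of the second phase over the first 2.0

- the form that holds most of the catalyst when 50% of the substrate are converted (fresh carrier / spent catalyst / spent carrier)
- its share of the catalyst then
- apparent order in spent carrier when 50% of the substrate are converted (percent change of the rate of making product for one percent more spent carrier charged)
- factor on the rate of making product when 50% of the substrate are converted if spent carrier is charged twice over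

- in the second phase: salt in the second phase, spent salt in the second phase; everything else is in the first
- charges count per volume of the first phase; a concentration in a rate is the amount of a species over the volume of its own phase; every rate counts per litre of the first phase
- what has gone from substrate into another species counts as reacted, even if it can come back
- charge of substrate (flask): 0.40 M

    spent carrier + salt in the second phase ⇌ fresh carrier + spent salt in the second phase (K1 = 0.281, k1 = 0.0669 /M/min)
    substrate + fresh carrier → spent catalyst (k2 = 0.0118 /M/min)
    substrate + fresh carrier → product + spent carrier (k3 = 0.379 /M/min)
    substrate ⇌ dormant form (K4 = 21, k4 = 5.33 × 10⁻⁴ /min)

First we add the reload. The carrier is charged spent, and salt across the phase boundary makes it fresh at g1 = 2.41 /h per spent carrier, slower than fresh carrier is used on substrate, at g2 = 9.10 /h. Leaving the back step aside, the fresh fraction opens at g1/(g1+g2) = 20.9%, so spent carrier is the resting state of the working round, and product opens at 7.62 mM/h.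

Next we add the death step. Substrate and fresh carrier also give spent catalyst, and since both steps have the same two reactants, their rates stay in the ratio of their constants. Each carrier lost therefore comes with k3/k2 = 32.1 products. This gives the catalyst budget B, the product a charge can make before it is dead, equal to the carrier charged times k3/k2: 0.128 M, or 32.1% of the substrate charged. The dead share of the catalyst equals product made over B.

Last comes the dormant form, which opens at 12.8 mM/h, faster than product, so product opens with 37.3% of the substrate reacted. Held to 50% conversion, that share gives a dead share of 58.1%. But on that figure the fresh fraction at that point is 34.6% and 41.9% of the catalyst lives, so by our reckoning the ratio of product rate to dormant rate has dropped to 0.693 of its opening value, and we read our figure as high. Holding that closing ratio from the start, the same reckoning gives a dead share of 45.5%. At the closing fresh fraction, spent carrier ties spent catalyst at 39.5%, below both figures, so we commit to spent catalyst. Doubling the charge doubles B, while the opening product share rises from 37.3% to 54.4%, so less of the catalyst is lost: we expect an order above 1 and a factor above 2.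

The forecast names spent catalyst at 51% (46% to 56%), an order of 1.2 (1.05 to 1.35) and a factor of 2.4 (2.15 to 2.6), on these grounds: “Charging more carrier gets to half conversion sooner with less catalyst lost on the way”.

The simulation reaches 50% conversion at 14.5 h, with spent catalyst at 51.6%, spent carrier at 33.6% and fresh carrier at 14.8%. The order is 1.2 and the factor 2.35.

By the budget rule, 51.6% of B is 0.0660 M of product at 50% conversion. The death step is the largest single effect on this flask's rate: the same run without it gives 2.05 times the rate at 50% conversion, and its order in spent carrier is 0.92. Run on to 300 h, the flask holds spent catalyst at 96.8% of the catalyst, and product at 31.1% of the substrate charged, against a budget of 32.1%.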